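Ring A is disconnected at C3–C4, the bond between the ketone carbon and the gem-dimethyl carbon. Read backwards, C4 with its two methyl groups is the tertiary radical of an isopropenyl group and the C3 carbonyl is a nitrile carbon. The precursor is therefore a monocyclic ring B cyclohexene from (R)-carvone, whose own isopropenyl group sits on C5, with methyl and 2-cyanoethyl on C10 and the oxygenated C11 on C9. One iron-hydride hydrogen-atom-transfer cyclisation then creates the C3–C4 bond, the C4 quaternary centre, the C3 ketone and the trans-fused ring A together. Isofraxidin is attached last.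

Key step: step 9

Remark: drimane numbering is used for the decalin and for its monocyclic precursors (C11 is the OCH2 carbon on C9). The target is read as (5R,9R,10S): a trans-decalin with CH2OAr on the face opposite to the C10 methyl (alpha face; the methyl face is beta). (R)-carvone, isofraxidin and Bu3SnCH2I are taken as commercial.

Step 1
Reactants: 1 (R)-(−)-carvone
Product: 3 (5R)-2,6-dimethyl-5-(prop-1-en-2-yl)cyclohex-2-en-1-one (6-methylcarvone; both C6 epimers), via lithium dienolate 2 (not isolated)
Conditions: LiN(iPr)2, THF, −78 °C; MeI, −78 to 0 °C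
Reagents that add atoms: iodomethane CI
Why: Kinetic enolate alkylation, in which LiN(iPr)2 removes the alpha-prime proton (the future C10) and the cross-conjugated enolate is C-methylated, the configuration of the new centre being irrelevant because it is planarised again in step 2.

Step 2
Reactants: 3 6-methylcarvone
Product: 5 (5S,6S)-6-allyl-2,6-dimethyl-5-(prop-1-en-2-yl)cyclohex-2-en-1-one, via lithium dienolate 4 (not isolated)
Conditions: LiN(iPr)2, THF, −78 °C; allyl bromide, DMPU, −78 °C to rt
Reagents that add atoms: allyl bromide C=CCBr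
Why: Second enolate alkylation, in which allyl bromide attacks the tetrasubstituted enolate on the face opposite to the adjacent isopropenyl group, setting the quaternary carbon (future C10) with allyl trans and methyl cis to isopropenyl.

Step 3
Reactants: 5 allyl ketone
Product: 6 2,3-epoxide of 5 with the oxirane on the alpha face (trans to isopropenyl and to the quaternary methyl)
Conditions: 30% aq H2O2, NaOH (0.3 equiv), MeOH, 0 °C
Reagents that add atoms: hydrogen peroxide OO
Why: Weitz–Scheffer nucleophilic epoxidation touches only the enone, and hydroperoxide should add to the beta carbon (future C7) anti to the isopropenyl group as in carvone itself, which places the oxirane on the alpha face.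

Step 4
Reactants: 6 epoxy ketone
Product: 9 (1R,4R,5S)-4-allyl-2,4-dimethyl-5-(prop-1-en-2-yl)cyclohex-2-en-1-ol (hydroxyl trans to isopropenyl), via epoxy hydrazone 7 (not isolated), via alkenyl diazene 8 (not isolated)
Conditions: N2H4·H2O, AcOH (cat.), MeOH, 0 °C to rt
Reagents that add atoms: none
Why: Wharton transposition, in which the hydrazone opens the oxirane to an alkenyl diazene that loses N2, so that the oxygen stays on C7 with its alpha configuration, the alkene moves to C8=C9 and C9 becomes CH.

Step 5
Reactants: 9 allylic alcohol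
Product: 11 tributyl({[(1R,4R,5S)-4-allyl-2,4-dimethyl-5-(prop-1-en-2-yl)cyclohex-2-en-1-yl]oxy}methyl)stannane, via potassium alkoxide 10 (not isolated)
Conditions: KH, THF, 0 °C; Bu3SnCH2I, 18-crown-6 (cat.), rt
Reagents that add atoms: tributyl(iodomethyl)stannane CCCC[Sn](CCCC)(CCCC)CI
Why: Williamson etherification of the potassium alkoxide with the reactive iodomethylstannane, without change at any stereocentre.

Step 6
Reactants: 11 stannylmethyl ether
Product: 14 tert-butyl{[(1R,5S,6S)-6-allyl-2,6-dimethyl-5-(prop-1-en-2-yl)cyclohex-2-en-1-yl]methoxy}dimethylsilane, via lithiomethyl ether 12 (not isolated), via lithium alkoxide 13 (not isolated)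
Conditions: n-BuLi, THF, −78 °C; then TBSCl, DMPU, −78 °C to rt
Reagents that add atoms: tert-butyldimethylsilyl chloride CC(C)(C)[Si](C)(C)Cl
Why: Wittig–Still [2,3]-sigmatropic rearrangement, in which tin–lithium exchange gives the alpha-alkoxy carbanion that is passed suprafacially from the alpha oxygen on C7 to C9, so that C9 receives C11 on the alpha face (cis to the allyl chain, H on the methyl face) while the alkene returns to C7=C8 and the temporary C7–O bond is cleaved, the alkoxide being silylated in the same flask.

Step 7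
Reactants: 14 silyl ether
Product: 16 3-[(1S,2R,6S)-2-({[tert-butyl(dimethyl)silyl]oxy}methyl)-1,3-dimethyl-6-(prop-1-en-2-yl)cyclohex-3-en-1-yl]propan-1-ol, via trialkylborane 15 (not isolated)
Conditions: Sia2BH (from BH3·THF and 2-methylbut-2-ene), THF, 0 °C; then 3 M aq NaOH, 30% H2O2, 0 °C to rt
Reagents that add atoms: hydrogen peroxide OO
Why: Hydroboration–oxidation, in which the bulky dialkylborane should add anti-Markovnikov to the monosubstituted allyl alkene much faster than to the hindered isopropenyl or the trisubstituted ring alkene, giving the primary alcohol whose carbon becomes C3.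

Step 8
Reactants: 16 primary alcohol
Product: 19 3-[(1S,2R,6S)-2-({[tert-butyl(dimethyl)silyl]oxy}methyl)-1,3-dimethyl-6-(prop-1-en-2-yl)cyclohex-3-en-1-yl]propanenitrile, via aldehyde 17 (not isolated), via aldimine 18 (not isolated)
Conditions: TEMPO (10 mol %), PhI(OAc)2, NH4OAc, MeCN/H2O (9:1), rt
Reagents that add atoms: ammonium acetate CC(=O)[O-].[NH4+]
Why: One-pot oxidation–imination–oxidation, in which the alcohol is oxidised to the aldehyde, condensed with ammonia to the N–H aldimine and oxidised on to the nitrile under conditions that leave the alkenes and the silyl ether alone.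

Step 9
Reactants: 19 nitrile
Product: 22 (4aS,5R,8aR)-5-(hydroxymethyl)-1,1,4a,6-tetramethyl-3,4,4a,5,8,8a-hexahydronaphthalen-2(1H)-one, via ketimine 20 (not isolated), via silyl ether ketone 21 (not isolated)
Conditions: Fe(acac)3 [iron tris(acetylacetonate)] (0.5 equiv), PhSiH3, EtOH (0.01 M), 60 °C; then 2 M aq HCl, THF, rt
Reagents that add atoms: water O
Why: An iron hydride formed from Fe(acac)3, PhSiH3 and ethanol transfers a hydrogen atom to the CH2 terminus of the isopropenyl group, the tertiary C4 radical adds to the nitrile carbon C3, and the iminyl radical is reduced to the N–H ketimine, which the acidic work-up hydrolyses to the C3 ketone while also cleaving the silyl ether. The closest known reaction type is the hydrogen-atom-transfer-initiated reductive cyclisation of alkene-tethered nitriles to alpha-quaternary cycloalkanones. Ring A is closed in the 6-exo-dig mode. No stereocentre is created, since C4 ends with two methyl groups, and the trans ring fusion follows from the trans, diequatorial arrangement of the isopropenyl group on C5 and the cyanoethyl chain on C10 fixed in step 2. The step needs hydrogen-atom transfer to the unhindered 1,1-disubstituted alkene in preference to the more crowded trisubstituted C7=C8 alkene, and cyclisation faster than reduction of the radical; the first should be secured by the steric difference between the two alkenes, the second by high dilution and by the quaternary C10, which holds chain and radical close.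

Step 10
Reactants: 22 keto alcohol; 23 isofraxidin (7-hydroxy-6,8-dimethoxy-2H-chromen-2-one)
Product: 25 6,8-dimethoxy-7-{[(1R,4aR,8aS)-2,5,5,8a-tetramethyl-6-oxo-1,4,4a,5,6,7,8,8a-octahydronaphthalen-1-yl]methoxy}-2H-chromen-2-one (CNP0127079.1), via alkoxyphosphonium salt 24 (not isolated)
Conditions: PPh3, DIAD, THF, 0 to 40 °C
Reagents that add atoms: none
Why: Mitsunobu etherification, in which the primary alcohol is activated as its alkoxyphosphonium ion and displaced at the non-stereogenic C11 by the acidic phenol, so that C9 is untouched and the ketone and alkene are inert.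

Compound list
1 | (R)-(−)-carvone, (5R)-2-methyl-5-(prop-1-en-2-yl)cyclohex-2-en-1-one | O=C1C(C)=CC[C@@H](C(C)=C)C1 | starting material
2 | lithium cross-conjugated dienolate of 1 (not isolated) | [Li]OC1=C[C@H](C(C)=C)CC=C1C | intermediate
3 | (5R)-2,6-dimethyl-5-(prop-1-en-2-yl)cyclohex-2-en-1-one (6-methylcarvone, both C6 epimers) | O=C1C(C)=CC[C@@H](C(C)=C)C1C | intermediate
4 | lithium dienolate of 3 (not isolated) | [Li]OC1=C(C)[C@H](C(C)=C)CC=C1C | intermediate
5 | (5S,6S)-6-allyl-2,6-dimethyl-5-(prop-1-en-2-yl)cyclohex-2-en-1-one (allyl trans, methyl cis to isopropenyl) | O=C1C(C)=CC[C@@H](C(C)=C)[C@@]1(CC=C)C | intermediate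
6 | 2,3-epoxide of 5, oxirane trans to isopropenyl and to the quaternary methyl | O=C1[C@]2(C)O[C@@H]2C[C@@H](C(C)=C)[C@@]1(CC=C)C | intermediate
7 | hydrazone of 6 (not isolated) | NN=C1[C@]2(C)O[C@@H]2C[C@@H](C(C)=C)[C@@]1(CC=C)C | intermediate
8 | alkenyl diazene from opening of the oxirane of 7 (not isolated) | N=NC1=C(C)[C@H](O)C[C@@H](C(C)=C)[C@@]1(CC=C)C | intermediate
9 | (1R,4R,5S)-4-allyl-2,4-dimethyl-5-(prop-1-en-2-yl)cyclohex-2-en-1-ol (hydroxyl trans to isopropenyl) | O[C@@H]1C[C@@H](C(C)=C)[C@@](CC=C)(C)C=C1C | intermediate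
10 | potassium alkoxide of 9 (not isolated) | [K+].[O-][C@@H]1C[C@@H](C(C)=C)[C@@](CC=C)(C)C=C1C | intermediate
11 | tributylstannylmethyl ether of 9 | CCCC[Sn](CCCC)(CCCC)CO[C@@H]1C[C@@H](C(C)=C)[C@@](CC=C)(C)C=C1C | intermediate
12 | lithiomethyl ether of 9 (not isolated) | [Li]CO[C@@H]1C[C@@H](C(C)=C)[C@@](CC=C)(C)C=C1C | intermediate
13 | lithium [(1R,5S,6S)-6-allyl-2,6-dimethyl-5-(prop-1-en-2-yl)cyclohex-2-en-1-yl]methoxide (not isolated) | [Li]OC[C@@H]1C(C)=CC[C@@H](C(C)=C)[C@@]1(CC=C)C | intermediate
14 | tert-butyl{[(1R,5S,6S)-6-allyl-2,6-dimethyl-5-(prop-1-en-2-yl)cyclohex-2-en-1-yl]methoxy}dimethylsilane (CH2O cis to allyl, trans to the quaternary methyl and to isopropenyl) | CC(C)(C)[Si](C)(C)OC[C@@H]1C(C)=CC[C@@H](C(C)=C)[C@@]1(CC=C)C | intermediate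
15 | alkylbis(3-methylbutan-2-yl)borane from 14 (not isolated) | CC(C)(C)[Si](C)(C)OC[C@@H]1C(C)=CC[C@@H](C(C)=C)[C@@]1(CCCB(C(C)C(C)C)C(C)C(C)C)C | intermediate
16 | 3-[(1S,2R,6S)-2-({[tert-butyl(dimethyl)silyl]oxy}methyl)-1,3-dimethyl-6-(prop-1-en-2-yl)cyclohex-3-en-1-yl]propan-1-ol | CC(C)(C)[Si](C)(C)OC[C@@H]1C(C)=CC[C@@H](C(C)=C)[C@@]1(CCCO)C | intermediate
17 | corresponding propanal (not isolated) | CC(C)(C)[Si](C)(C)OC[C@@H]1C(C)=CC[C@@H](C(C)=C)[C@@]1(CCC=O)C | intermediate
18 | corresponding N–H aldimine (not isolated) | CC(C)(C)[Si](C)(C)OC[C@@H]1C(C)=CC[C@@H](C(C)=C)[C@@]1(CCC=N)C | intermediate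
19 | 3-[(1S,2R,6S)-2-({[tert-butyl(dimethyl)silyl]oxy}methyl)-1,3-dimethyl-6-(prop-1-en-2-yl)cyclohex-3-en-1-yl]propanenitrile | CC(C)(C)[Si](C)(C)OC[C@@H]1C(C)=CC[C@@H](C(C)=C)[C@@]1(CCC#N)C | intermediate
20 | N–H ketimine of 21 (not isolated) | CC(C)(C)[Si](C)(C)OC[C@@H]1C(C)=CC[C@H]2C(C)(C)C(=N)CC[C@]12C | intermediate
21 | (4aS,5R,8aR)-5-({[tert-butyl(dimethyl)silyl]oxy}methyl)-1,1,4a,6-tetramethyl-3,4,4a,5,8,8a-hexahydronaphthalen-2(1H)-one (not isolated) | CC(C)(C)[Si](C)(C)OC[C@@H]1C(C)=CC[C@H]2C(C)(C)C(=O)CC[C@]12C | intermediate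
22 | (4aS,5R,8aR)-5-(hydroxymethyl)-1,1,4a,6-tetramethyl-3,4,4a,5,8,8a-hexahydronaphthalen-2(1H)-one, (5R,9R,10S)-11-hydroxydrim-7-en-3-one | OC[C@@H]1C(C)=CC[C@H]2C(C)(C)C(=O)CC[C@]12C | intermediate
23 | isofraxidin, 7-hydroxy-6,8-dimethoxy-2H-chromen-2-one | COc1cc2ccc(=O)oc2c(OC)c1O | starting material
24 | alkoxytriphenylphosphonium salt of 22 with the phenoxide of 23 (not isolated) | COc1cc2ccc(=O)oc2c(OC)c1[O-].c1ccccc1[P+](c1ccccc1)(c1ccccc1)OC[C@@H]1C(C)=CC[C@H]2C(C)(C)C(=O)CC[C@]12C | intermediate
25 | 6,8-dimethoxy-7-{[(1R,4aR,8aS)-2,5,5,8a-tetramethyl-6-oxo-1,4,4a,5,6,7,8,8a-octahydronaphthalen-1-yl]methoxy}-2H-chromen-2-one | COc1cc2ccc(=O)oc2c(OC)c1OC[C@@H]1C(C)=CC[C@H]2C(C)(C)C(=O)CC[C@]12C | target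

Total step count: 10
Longest linear sequence: 10 steps (1 to 25)

Steps most likely to fail

Step 9. The tertiary radical may be reduced, or hydrogen-atom transfer may go to the ring alkene, before the slow closure onto the nitrile. The fallback sets out from alcohol 16. Oxidation with TEMPO and PhI(OAc)2 in CH2Cl2, without the ammonium salt, stops at aldehyde 17, which is isolated. The same iron hydride conditions (Fe(acac)3, PhSiH3, EtOH) then close ring A by addition of the C4 radical to the far more reactive aldehyde carbonyl, a closure known for alkene-tethered ketones, and should give the ring-closed C3 alcohol F1 as a mixture of C3 epimers. Dess–Martin periodinane oxidises it to silyl ether ketone 21, and aqueous HCl in THF gives 22, where the route is rejoined.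

Step 4. Hydrazone formation at a carbonyl flanked by two fully substituted carbons may be too slow, so that hydrazine opens the oxirane instead. The fallback sets out from epoxy ketone 6. NaBH4 in MeOH should give the epoxy alcohol F2 (either carbinol epimer serves). NaH, CS2 and MeI give the S-methyl xanthate F3. Bu3SnH and AIBN in benzene at 80 °C generate the C9 radical, which opens the neighbouring oxirane, and the alkoxyl radical takes hydrogen from the stannane to give allylic alcohol 9, where the route is rejoined.

Step 10. Substitution at the beta-branched, axial C11 by a phenol flanked by two methoxy groups may be slower than consumption of the betaine. The fallback sets out from keto alcohol 22. Tf2O and 2,6-lutidine in CH2Cl2 at −78 °C give the primary triflate F4, which is displaced by the cesium phenoxide of isofraxidin 23 (Cs2CO3, DMF, 0 °C to rt) to give 25 directly.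

Further compounds
F1 | step 9 | (4aS,5R,8aR)-5-({[tert-butyl(dimethyl)silyl]oxy}methyl)-1,1,4a,6-tetramethyl-1,2,3,4,4a,5,8,8a-octahydronaphthalen-2-ol (both C2 epimers) | CC(C)(C)[Si](C)(C)OC[C@@H]1C(C)=CC[C@H]2C(C)(C)C(O)CC[C@]12C
F2 | step 4 | epoxy alcohol from reduction of the ketone of 6 (carbinol configuration open) | OC1[C@]2(C)O[C@@H]2C[C@@H](C(C)=C)[C@@]1(CC=C)C
F3 | step 4 | O-alkyl S-methyl xanthate of F2 | CSC(=S)OC1[C@]2(C)O[C@@H]2C[C@@H](C(C)=C)[C@@]1(CC=C)C
F4 | step 10 | trifluoromethanesulfonate of 22 | O=S(=O)(OC[C@@H]1C(C)=CC[C@H]2C(C)(C)C(=O)CC[C@]12C)C(F)(F)F
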